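## Retrosynthetic overview

- **Feature:** ring A (C1–C5, C10) holds axial C19 and axial C20 on the same face as C6 at the adjacent centres C4, C5 and C10, which is the pattern left by a chair cation–olefin closure. The δ-lactone (C10–C20–O–C7–C8–C9) ties spiro C10 to C9, the enolisable carbon next to oxygenated C11.
- **Key disconnection:** C4–C5 and C9–C10 are cut together. This leads back to a (3R,4S)-epoxy Z-alkene whose C20 oxygen is acylated by a bicyclo[3.2.1]oct-2-ene-1-carboxylic acid bearing the C9=C11 enol silane.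
- **Fragments:** the ester is split (Mitsunobu) into two parts. The allylic alcohol holds C1–C6, C10 and C18–C20 and comes from alkyne hydroalumination, Still–Gennari olefination and Sharpless epoxidation. The 17-nor C/D keto acid comes from Noyori hydrogenation, Frater–Seebach allylation, Wacker oxidation and an intramolecular Michael addition.
- **Ring order:** D (cyclopentanone), then C (Michael), then A and the δ-lactone together (key step), then the γ-lactone (C6 oxidation, closure onto C19). C16 methylenation and the C15 and C11 reductions come last.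

Key step: step 20

Assumption: atoms are labelled C1–C20 in ent-kaurane numbering throughout, and the sense of the chiral lithium amide in step 19 is assigned by analogy with the deprotonation of 4-tert-butylcyclohexanone by the same base, read on the exo face of ring C.

## Route

Step 1
Reactants: 1 prop-2-yn-1-ol; 2 2-(2-bromoethyl)-1,3-dioxolane
Product: 4 5-(1,3-dioxolan-2-yl)pent-2-yn-1-ol, via dilithium salt of prop-2-yn-1-ol 3 (not isolated)
Conditions: n-BuLi (2.1 equiv), THF–DMPU, −78 °C to rt
Reagents that add atoms: none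
Why: Acetylide alkylation (SN2 at the primary bromide), in which the alkoxide stays a spectator while the acetylide carbon joins C10 to C1 and brings in C3 as a masked aldehyde.

Step 2
Reactants: 4 5-(1,3-dioxolan-2-yl)pent-2-yn-1-ol
Product: 6 (Z)-5-(1,3-dioxolan-2-yl)-3-iodopent-2-en-1-ol, via cyclic sodium vinylalanate 5 (not isolated)
Conditions: NaAlH2(OCH2CH2OMe)2, THF, 0 °C to rt; then I2, −78 °C
Reagents that add atoms: iodine, [I][I]
Why: Hydroxyl-directed trans-hydroalumination places aluminium on C10 inside a five-membered alanate, hence cis to C6, and iodinolysis with retention gives the Z-iodide, so that the group that later replaces iodine (C20) stands cis to C6.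

Step 3
Reactants: 6 (Z)-5-(1,3-dioxolan-2-yl)-3-iodopent-2-en-1-ol
Product: 7 2-[(Z)-5-(benzyloxy)-3-iodopent-3-en-1-yl]-1,3-dioxolane
Conditions: NaH, BnBr, n-Bu4NI (cat.), THF, 0 °C to rt
Reagents that add atoms: benzyl bromide, BrCc1ccccc1
Why: Williamson etherification of the only hydroxyl group marks C6 as a benzyl ether, which resists base, hydride and the Lewis acid of the key step and is removed later by hydrogenolysis.

Step 4
Reactants: 7 2-[(Z)-5-(benzyloxy)-3-iodopent-3-en-1-yl]-1,3-dioxolane
Product: 8 (Z)-6-(benzyloxy)-4-iodohex-4-enal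
Conditions: 1 M HCl, THF, 45 °C
Reagents that add atoms: water, O
Why: Acid-catalysed acetal hydrolysis frees the C3 aldehyde, the vinyl iodide and the allylic benzyl ether being inert to dilute acid.

Step 5
Reactants: 8 (Z)-6-(benzyloxy)-4-iodohex-4-enal; 9 methyl 2-[bis(2,2,2-trifluoroethoxy)phosphoryl]propanoate
Product: 10 methyl (2Z,6Z)-8-(benzyloxy)-6-iodo-2-methylocta-2,6-dienoate
Conditions: KN(SiMe3)2, 18-crown-6, THF, −78 °C
Reagents that add atoms: none
Why: Still–Gennari olefination, in which fast irreversible collapse of the kinetic adduct of the trifluoroethyl phosphonate gives the Z-enoate and so puts the C19 carbon cis to the C2 chain, as an axial C19 requires.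

Step 6
Reactants: 10 methyl (2Z,6Z)-8-(benzyloxy)-6-iodo-2-methylocta-2,6-dienoate
Product: 11 (2Z,6Z)-8-(benzyloxy)-6-iodo-2-methylocta-2,6-dien-1-ol
Conditions: i-Bu2AlH (2.3 equiv), CH2Cl2, −78 °C
Reagents that add atoms: none
Why: 1,2-Reduction of the enoate with i-Bu2AlH gives the allylic alcohol without touching either alkene geometry or the vinyl iodide.

Step 7
Reactants: 11 (2Z,6Z)-8-(benzyloxy)-6-iodo-2-methylocta-2,6-dien-1-ol
Product: 12 {(2S,3R)-3-[(Z)-5-(benzyloxy)-3-iodopent-3-en-1-yl]-2-methyloxiran-2-yl}methanol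
Conditions: Ti(OiPr)4 (10 mol%), L-(+)-diethyl tartrate (12 mol%), t-BuOOH, 4 Å molecular sieves, CH2Cl2, −20 °C
Reagents that add atoms: tert-butyl hydroperoxide, CC(C)(C)OO
Why: Sharpless asymmetric epoxidation, in which only the C3=C4 alkene has a free allylic hydroxyl group and the L-(+)-tartrate catalyst turns a Z-allylic alcohol into the (2S,3R)-epoxy alcohol, fixing C3 (R) and C4 (S), any minor enantiomer being shed as a diastereomer after step 18.

Step 8
Reactants: 12 {(2S,3R)-3-[(Z)-5-(benzyloxy)-3-iodopent-3-en-1-yl]-2-methyloxiran-2-yl}methanol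
Product: 13 tert-butyldimethylsilyl ether of 12 (C19–OTBS)
Conditions: TBSCl, imidazole, CH2Cl2, 0 °C to rt
Reagents that add atoms: tert-butyldimethylsilyl chloride, CC(C)(C)[Si](C)(C)Cl
Why: Silylation of the primary alcohol, the bulky and weakly basic silyl ether keeping O19 out of the later epoxide opening.

Step 9
Reactants: 13 tert-butyldimethylsilyl ether of 12
Product: 15 (Z)-4-(benzyloxy)-2-{2-[(2R,3S)-3-{[(tert-butyldimethylsilyl)oxy]methyl}-3-methyloxiran-2-yl]ethyl}but-2-en-1-ol, via C10 vinyllithium 14 (not isolated)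
Conditions: t-BuLi (2.1 equiv), Et2O, −78 °C; HCHO (gas), −78 °C
Reagents that add atoms: formaldehyde, C=O
Why: Iodine–lithium exchange with retention (lithium chelated by the cis benzyloxy group) followed by hydroxymethylation installs C20 cis to C6, and at −78 °C the trisubstituted epoxide and the silyl ether are not attacked.

Step 10
Reactants: 16 tert-butyl 2-oxocyclopentane-1-carboxylate (racemic)
Product: 17 tert-butyl (1S,2S)-2-hydroxycyclopentane-1-carboxylate
Conditions: H2 (80 bar), RuCl2[(S)-BINAP] (0.5 mol%), CH2Cl2, 50 °C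
Reagents that add atoms: none
Why: Noyori asymmetric hydrogenation of a β-keto ester, in which the (S)-BINAP catalyst sets the carbinol carbon (C15) as S while the labile C8 centre epimerises (dynamic kinetic resolution, trans product), only the carbinol configuration mattering for step 11.

Step 11
Reactants: 17 tert-butyl (1S,2S)-2-hydroxycyclopentane-1-carboxylate; 18 allyl bromide
Product: 20 tert-butyl (1S,2S)-1-allyl-2-hydroxycyclopentane-1-carboxylate, via dilithium enolate alkoxide 19 (not isolated)
Conditions: LiN(i-Pr)2 (2.2 equiv), THF–DMPU, −78 to −20 °C; allyl bromide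
Reagents that add atoms: none
Why: Frater–Seebach alkylation, in which the chelated dilithium enolate–alkoxide is allylated on the face opposite to the C15 oxygen and thereby sets quaternary C8 in the configuration of the target.

Step 12
Reactants: 20 tert-butyl (1S,2S)-1-allyl-2-hydroxycyclopentane-1-carboxylate
Product: 22 tert-butyl (R)-1-allyl-2-oxocyclopent-3-ene-1-carboxylate (C8 unchanged in space; the descriptor changes by ranking only), via (S)-allyl keto ester 21 (not isolated)
Conditions: 2-iodoxybenzoic acid (3.5 equiv), DMSO, 75 °C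
Reagents that add atoms: none
Why: 2-Iodoxybenzoic acid oxidises the alcohol to the ketone and, at this temperature, dehydrogenates its only enolisable side (C16–C13) to the cyclopentenone, the auxiliary C15 stereocentre being erased after it has done its work.

Step 13
Reactants: 22 tert-butyl (R)-1-allyl-2-oxocyclopent-3-ene-1-carboxylate
Product: 23 tert-butyl (S)-2-oxo-1-(2-oxopropyl)cyclopent-3-ene-1-carboxylate
Conditions: PdCl2 (10 mol%), CuCl, O2 (1 atm), DMF–H2O (7:1), rt
Reagents that add atoms: water, O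
Why: Wacker–Tsuji oxidation, in which Markovnikov hydroxypalladation of the terminal alkene gives the methyl ketone (C11=O, C12H3) while the electron-poor enone alkene does not compete.

Step 14
Reactants: 23 tert-butyl (S)-2-oxo-1-(2-oxopropyl)cyclopent-3-ene-1-carboxylate
Product: 25 tert-butyl (1S,5S)-3,7-dioxobicyclo[3.2.1]octane-1-carboxylate, via bicyclic potassium enolate 24 (not isolated)
Conditions: KN(SiMe3)2 (1.05 equiv), THF, −78 to 0 °C; AcOH
Reagents that add atoms: none
Why: Intramolecular Michael addition (6-enolendo-exo-trig), in which the methyl ketone enolate reaches C13 only on the face that carries the side chain, so that C13 is set by C8 and ring C closes, the competing five-ring aldol addition being reversible.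

Step 15
Reactants: 25 tert-butyl (1S,5S)-3,7-dioxobicyclo[3.2.1]octane-1-carboxylate
Product: 28 tert-butyl (1S,5R,7R)-7-hydroxy-3-oxobicyclo[3.2.1]octane-1-carboxylate (endo C15–OH), via C11 dimethyl ketal 26 (not isolated), via hydroxy ketal 27 (not isolated)
Conditions: HC(OMe)3, TsOH (5 mol%), MeOH, rt; NaBH4, 0 °C; 1 M HCl, THF, rt
Reagents that add atoms: trimethyl orthoformate, COC(OC)OC (methoxy groups of 26 and 27); water, O (carbonyl oxygen of 28)
Why: Telescoped ketalisation, reduction and hydrolysis, in which only the open C11 ketone forms a ketal, borohydride attacks the neopentyl C15 ketone from the exo face (away from the C9–C11–C12 bridge) to give the endo alcohol, and dilute acid returns the C11 ketone.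

Step 16
Reactants: 28 tert-butyl (1S,5R,7R)-7-hydroxy-3-oxobicyclo[3.2.1]octane-1-carboxylate
Product: 29 (1S,5R,7R)-7-hydroxy-3-oxobicyclo[3.2.1]octane-1-carboxylic acid
Conditions: CF3CO2H–CH2Cl2 (1:3), 0 °C to rt
Reagents that add atoms: none
Why: Acidolysis of the tert-butyl ester (loss of isobutene) needs no attack at the hindered carbonyl group and leaves ketone and alcohol untouched.

Step 17
Reactants: 29 (1S,5R,7R)-7-hydroxy-3-oxobicyclo[3.2.1]octane-1-carboxylic acid
Product: 31 (1S,5R,7R)-7-[(tert-butyldimethylsilyl)oxy]-3-oxobicyclo[3.2.1]octane-1-carboxylic acid, via silyl ether silyl ester 30 (not isolated)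
Conditions: TBSOTf (2.5 equiv), 2,6-lutidine, CH2Cl2, 0 °C; then THF–H2O–AcOH, rt
Reagents that add atoms: tert-butyldimethylsilyl triflate, CC(C)(C)[Si](C)(C)OS(=O)(=O)C(F)(F)F
Why: Silylation of the hindered endo alcohol with the silyl triflate, the silyl ester formed alongside being hydrolysed selectively by aqueous acetic acid.

Step 18
Reactants: 31 (1S,5R,7R)-7-[(tert-butyldimethylsilyl)oxy]-3-oxobicyclo[3.2.1]octane-1-carboxylic acid; 15 allylic alcohol from step 9
Product: 32 epoxy-diene keto ester, the C20 ester of acid 31 with alcohol 15 (5Z; 3R,4S-epoxide; 8S,13R,15R; C11 ketone)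
Conditions: PPh3, DIAD, toluene, 0 °C to rt
Reagents that add atoms: none
Why: Mitsunobu esterification activates the primary allylic alcohol rather than the hindered bridgehead acid, so the carboxylate displaces at C20 (SN2) under neutral conditions that spare epoxide, ketone and silyl ethers.

Step 19
Reactants: 32 epoxy-diene keto ester
Product: 34 C9=C11 tert-butyldimethylsilyl enol ether of 32 (all stereocentres unchanged), via C9=C11 lithium enolate 33 (not isolated)
Conditions: (S,S)-[PhCH(Me)]2NH, n-BuLi, LiCl, THF, −78 °C; TBSOTf, −78 °C; Et3N, aq. NaHCO3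
Reagents that add atoms: tert-butyldimethylsilyl triflate, CC(C)(C)[Si](C)(C)OS(=O)(=O)C(F)(F)F
Why: Reagent-controlled kinetic deprotonation with a chiral lithium amide, the reaction known for desymmetrising bicyclo[3.2.1]octan-3-ones, in which C9 and C12 differ only by bridgehead substituents lying near the ring plane, so the (S,S)-base with LiCl should take the exo proton at C9, and O-silylation at −78 °C fixes the enol silane before the triflate can touch the epoxide.

Step 20
Reactants: 34 C9=C11 tert-butyldimethylsilyl enol ether of 32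
Product: 35 17-nor spirolactone with equatorial 3-OH, 11-oxo, 6-O-benzyl, 19-O-TBS and endo 15-O-TBS (ring A chair: C19 and C20 axial and cis, H5 axial on the other face, C6 and C9 equatorial; C10 on the exo face of C9)
Conditions: MeAlCl2 (2.5 equiv), CH2Cl2 (2 mM), −78 °C; then H2O
Reagents that add atoms: none
Why: Proposed new method: MeAlCl2 binds the epoxide oxygen and loosens the tertiary C4–O bond, C5 of the Z-alkene attacks C4 from the rear through a chair (6-endo with respect to both epoxide and alkene, ring A), and the charge building at C10 is quenched on the opposite alkene face by C9 of the enol silane, held within reach by the C7 ester in its s-cis form (6-exo-trig at C10, 6-enolexo at C9, δ-lactone), after which loss of the silyl group to chloride leaves the C11 ketone. The closest known reaction type is the MeAlCl2-promoted epoxy-polyene cyclisation ended by a carbon-tethered silyl enol ether, and the ring closure of epoxygeranyl acetate shows that an alkene with one allylic oxygen still opens such an epoxide, whereas the ester tether, the spiro mode of termination and the second allylic oxygen at C20 are without precedent. C4 is set by inversion at the Sharpless-derived epoxide carbon, which turns the substituent cis to the chain (C19) axial and O3 equatorial, and C5 and C10 follow from anti addition across the Z-alkene in the chair, which makes C20 axial (cis to C19 and C6) and C9 equatorial, a result reinforced in any stepwise variant by axial C19 blocking the other face of C10. C9 is set by attack through the exo lobe of the bicyclo[3.2.1]octene, which stands about 60° from the C8–C7 bond and is the only lobe the tether can bring to C10, the endo face being covered by the C15–C16 bridge and its silyl ether. The step needs C–C capture to outrun attack of the ester carbonyl oxygen on C10 (dioxolanylium ion), proton loss from C1 and the 1,2-hydride shift to a 3-ketone, which the higher carbon nucleophilicity and pre-organisation of the enol silane, high dilution, −78 °C and a Lewis acid whose methyl group destroys stray protic acid are meant to secure.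

Step 21
Reactants: 35 17-nor spirolactone (3-OH)
Product: 36 3-O-(imidazol-1-ylthiocarbonyl) derivative of 35
Conditions: (imidazol-1-yl)2C=S, DMAP (cat.), toluene, 90 °C
Reagents that add atoms: 1,1'-thiocarbonyldiimidazole, S=C(n1ccnc1)n1ccnc1
Why: Acylation of the equatorial C3 alcohol, the only free hydroxyl group, prepares the Barton–McCombie deoxygenation without a strong base that could epimerise C9.

Step 22
Reactants: 36 3-O-(imidazol-1-ylthiocarbonyl) derivative of 35
Product: 37 3-deoxy spirolactone (C3H2; otherwise as 35)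
Conditions: Bu3SnH, AIBN (cat.), toluene, 110 °C
Reagents that add atoms: none
Why: Barton–McCombie deoxygenation, in which the stannyl radical adds to sulfur, the secondary C3 radical is released and takes hydrogen from Bu3SnH, and no stereocentre is touched.

Step 23
Reactants: 37 3-deoxy spirolactone
Product: 38 C6 primary alcohol (benzyl removed; otherwise as 37)
Conditions: H2 (1 atm), Pd/C (10%), EtOAc, rt
Reagents that add atoms: none
Why: Hydrogenolysis of the benzyl ether frees the C6 alcohol, while ketone, lactone and silyl ethers are inert and no alkene is present.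

Step 24
Reactants: 38 C6 primary alcohol
Product: 40 C6 carboxylic acid (19-O-TBS and 15-O-TBS retained), via C6 aldehyde 39 (not isolated)
Conditions: AZADO (5 mol%), PhI(OAc)2 (2.5 equiv), MeCN–H2O, rt
Reagents that add atoms: water, O
Why: Nitroxyl-catalysed oxidation (the unhindered 2-azaadamantane N-oxyl suits a crowded primary alcohol) takes C6 through the aldehyde hydrate to the acid while O19 and O15 are still silylated, which fixes the direction of the later lactone.

Step 25
Reactants: 40 C6 carboxylic acid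
Product: 42 17-nor bis-lactone with endo 15-OH and 11-oxo (γ-lactone C6(=O)–O–C19 cis-fused on ring A), via dihydroxy acid 41 (not isolated)
Conditions: 48% aq. HF, MeCN, rt
Reagents that add atoms: none
Why: Acidic desilylation frees O19 and O15, and the axial C19 hydroxymethyl group closes onto the cis C6 acid to the five-membered lactone (5-exo-trig) without a base that could epimerise C9 or C5.

Step 26
Reactants: 42 17-nor bis-lactone (15-OH, 11-oxo)
Product: 43 17-nor bis-lactone 11,15-dione
Conditions: Dess–Martin periodinane, CH2Cl2, rt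
Reagents that add atoms: none
Why: Dess–Martin oxidation of the only remaining alcohol gives the C15 ketone under neutral conditions.

Step 27
Reactants: 43 17-nor bis-lactone 11,15-dione
Product: 47 16-methylene-11,15-dione (C16=C17 enone), via C15 lithium enolate 44 (not isolated), via exo C16 Mannich base 45 (not isolated), via Mannich base methiodide 46 (not isolated)
Conditions: LiN(SiMe3)2 (1.05 equiv), THF, −78 °C; Me2N=CH2 I; MeI, rt; DBU, CH2Cl2
Reagents that add atoms: N,N-dimethylmethyleneiminium iodide (Eschenmoser's salt), C=[N+](C)C.[I-]; iodomethane, CI (methyl group of 46 only)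
Why: Eschenmoser methylenation (Mannich reaction of the kinetic enolate, quaternisation, elimination), in which the exo proton at C16 is open whereas the axial proton at C12 is 1,3-diaxial to spiro C10 and the C9 proton lies in the carbonyl plane, so the C15 ketone should be enolised first.

Step 28
Reactants: 47 16-methylene-11,15-dione
Product: 48 11-oxo allylic alcohol (endo 15-OH, C16=C17)
Conditions: NaBH4, CeCl3·7H2O, MeOH, −78 °C
Reagents that add atoms: none
Why: Luche reduction, in which 1,2-attack of hydride on the exo face of the enone gives the endo C15 alcohol of the target, while the C11 ketone, screened by the C15–C16 bridge above and axial C10 beside it, should react more slowly at −78 °C.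

Step 29
Reactants: 48 11-oxo allylic alcohol
Product: 49 guidongnin
Conditions: Me4NBH(OAc)3, MeCN–AcOH, −20 °C
Reagents that add atoms: none
Why: Hydroxyl-directed reduction (Evans–Saksena type), in which the endo C15 hydroxyl group, which sits over C11, exchanges onto boron and delivers hydride to the endo face, giving the equatorial exo C11 alcohol that external hydride does not favour.

## Compound list

1 | prop-2-yn-1-ol | C#CCO | starting material
2 | 2-(2-bromoethyl)-1,3-dioxolane | BrCCC1OCCO1 | starting material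
3 | dilithium salt of prop-2-yn-1-ol | [Li]C#CCO[Li] | intermediate
4 | 5-(1,3-dioxolan-2-yl)pent-2-yn-1-ol | OCC#CCCC1OCCO1 | intermediate
5 | cyclic sodium vinylalanate (Al on C10, cis to C6) | [Na+].COCCO[Al-]1(OCCOC)OCC=C1CCC2OCCO2 | intermediate
6 | (Z)-5-(1,3-dioxolan-2-yl)-3-iodopent-2-en-1-ol | OC/C=C(\I)CCC1OCCO1 | intermediate
7 | 2-[(Z)-5-(benzyloxy)-3-iodopent-3-en-1-yl]-1,3-dioxolane | c1ccccc1COC/C=C(\I)CCC1OCCO1 | intermediate
8 | (Z)-6-(benzyloxy)-4-iodohex-4-enal | O=CCC/C(I)=C/COCc1ccccc1 | intermediate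
9 | methyl 2-[bis(2,2,2-trifluoroethoxy)phosphoryl]propanoate | COC(=O)C(C)P(=O)(OCC(F)(F)F)OCC(F)(F)F | starting material
10 | methyl (2Z,6Z)-8-(benzyloxy)-6-iodo-2-methylocta-2,6-dienoate | COC(=O)/C(C)=C\CC/C(I)=C/COCc1ccccc1 | intermediate
11 | (2Z,6Z)-8-(benzyloxy)-6-iodo-2-methylocta-2,6-dien-1-ol | OC/C(C)=C\CC/C(I)=C/COCc1ccccc1 | intermediate
12 | {(2S,3R)-3-[(Z)-5-(benzyloxy)-3-iodopent-3-en-1-yl]-2-methyloxiran-2-yl}methanol | c1ccccc1COC/C=C(\I)CC[C@H]1O[C@@]1(C)CO | intermediate
13 | tert-butyldimethylsilyl ether of 12 | c1ccccc1COC/C=C(\I)CC[C@H]1O[C@@]1(C)CO[Si](C)(C)C(C)(C)C | intermediate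
14 | C10 vinyllithium from 13 | [Li]/C(CC[C@H]1O[C@@]1(C)CO[Si](C)(C)C(C)(C)C)=C\COCc1ccccc1 | intermediate
15 | (Z)-4-(benzyloxy)-2-{2-[(2R,3S)-3-{[(tert-butyldimethylsilyl)oxy]methyl}-3-methyloxiran-2-yl]ethyl}but-2-en-1-ol | OC/C(=C\COCc1ccccc1)CC[C@H]1O[C@@]1(C)CO[Si](C)(C)C(C)(C)C | intermediate
16 | tert-butyl 2-oxocyclopentane-1-carboxylate | CC(C)(C)OC(=O)C1CCCC1=O | starting material
17 | tert-butyl (1S,2S)-2-hydroxycyclopentane-1-carboxylate | CC(C)(C)OC(=O)[C@H]1CCC[C@@H]1O | intermediate
18 | allyl bromide | C=CCBr | starting material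
19 | dilithium enolate alkoxide of 17 | CC(C)(C)OC(O[Li])=C1CCC[C@@H]1O[Li] | intermediate
20 | tert-butyl (1S,2S)-1-allyl-2-hydroxycyclopentane-1-carboxylate | CC(C)(C)OC(=O)[C@]1(CC=C)CCC[C@@H]1O | intermediate
21 | tert-butyl (S)-1-allyl-2-oxocyclopentane-1-carboxylate | CC(C)(C)OC(=O)[C@]1(CC=C)CCCC1=O | intermediate
22 | tert-butyl (R)-1-allyl-2-oxocyclopent-3-ene-1-carboxylate | CC(C)(C)OC(=O)[C@]1(CC=C)CC=CC1=O | intermediate
23 | tert-butyl (S)-2-oxo-1-(2-oxopropyl)cyclopent-3-ene-1-carboxylate | CC(C)(C)OC(=O)[C@]1(CC(C)=O)CC=CC1=O | intermediate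
24 | potassium C15=C16 enolate of 25 | C=1[C@@H]2CC(=O)C[C@](C2)(C(=O)OC(C)(C)C)C=1O[K] | intermediate
25 | tert-butyl (1S,5S)-3,7-dioxobicyclo[3.2.1]octane-1-carboxylate | C1[C@@H]2CC(=O)C[C@](C2)(C(=O)OC(C)(C)C)C1=O | intermediate
26 | C11 dimethyl ketal of 25 | C1[C@@H]2CC(OC)(OC)C[C@](C2)(C(=O)OC(C)(C)C)C1=O | intermediate
27 | endo C15 alcohol of ketal 26 | C1[C@@H]2CC(OC)(OC)C[C@](C2)(C(=O)OC(C)(C)C)[C@@H]1O | intermediate
28 | tert-butyl (1S,5R,7R)-7-hydroxy-3-oxobicyclo[3.2.1]octane-1-carboxylate | C1[C@@H]2CC(=O)C[C@](C2)(C(=O)OC(C)(C)C)[C@@H]1O | intermediate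
29 | (1S,5R,7R)-7-hydroxy-3-oxobicyclo[3.2.1]octane-1-carboxylic acid | C1[C@@H]2CC(=O)C[C@](C2)(C(=O)O)[C@@H]1O | intermediate
30 | silyl ether silyl ester of 29 | C1[C@@H]2CC(=O)C[C@](C2)(C(=O)O[Si](C)(C)C(C)(C)C)[C@@H]1O[Si](C)(C)C(C)(C)C | intermediate
31 | (1S,5R,7R)-7-[(tert-butyldimethylsilyl)oxy]-3-oxobicyclo[3.2.1]octane-1-carboxylic acid | C1[C@@H]2CC(=O)C[C@](C2)(C(=O)O)[C@@H]1O[Si](C)(C)C(C)(C)C | intermediate
32 | epoxy-diene keto ester (C20 ester of 31 with 15) | C1[C@@H]2CC(=O)C[C@](C2)(C(=O)OC/C(=C\COCc3ccccc3)CC[C@H]4O[C@@]4(C)CO[Si](C)(C)C(C)(C)C)[C@@H]1O[Si](C)(C)C(C)(C)C | intermediate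
33 | C9=C11 lithium enolate of 32 | C1[C@@H]2CC(O[Li])=C[C@](C2)(C(=O)OC/C(=C\COCc3ccccc3)CC[C@H]4O[C@@]4(C)CO[Si](C)(C)C(C)(C)C)[C@@H]1O[Si](C)(C)C(C)(C)C | intermediate
34 | C9=C11 tert-butyldimethylsilyl enol ether of 32 (key-step precursor) | C1[C@@H]2CC(O[Si](C)(C)C(C)(C)C)=C[C@](C2)(C(=O)OC/C(=C\COCc3ccccc3)CC[C@H]4O[C@@]4(C)CO[Si](C)(C)C(C)(C)C)[C@@H]1O[Si](C)(C)C(C)(C)C | intermediate
35 | 3-hydroxy-11-oxo 17-nor spirolactone (key-step product) | C1[C@@H]2CC(=O)[C@H]3[C@@]4(CC[C@@H](O)[C@@](C)(CO[Si](C)(C)C(C)(C)C)[C@H]4COCc5ccccc5)COC(=O)[C@]3(C2)[C@@H]1O[Si](C)(C)C(C)(C)C | intermediate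
36 | 3-O-(imidazol-1-ylthiocarbonyl) derivative of 35 | C1[C@@H]2CC(=O)[C@H]3[C@@]4(CC[C@@H](OC(=S)n6ccnc6)[C@@](C)(CO[Si](C)(C)C(C)(C)C)[C@H]4COCc5ccccc5)COC(=O)[C@]3(C2)[C@@H]1O[Si](C)(C)C(C)(C)C | intermediate
37 | 3-deoxy spirolactone | C1[C@@H]2CC(=O)[C@H]3[C@@]4(CCC[C@@](C)(CO[Si](C)(C)C(C)(C)C)[C@H]4COCc5ccccc5)COC(=O)[C@]3(C2)[C@@H]1O[Si](C)(C)C(C)(C)C | intermediate
38 | C6 primary alcohol | C1[C@@H]2CC(=O)[C@H]3[C@@]4(CCC[C@@](C)(CO[Si](C)(C)C(C)(C)C)[C@H]4CO)COC(=O)[C@]3(C2)[C@@H]1O[Si](C)(C)C(C)(C)C | intermediate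
39 | C6 aldehyde | C1[C@@H]2CC(=O)[C@H]3[C@@]4(CCC[C@@](C)(CO[Si](C)(C)C(C)(C)C)[C@H]4C=O)COC(=O)[C@]3(C2)[C@@H]1O[Si](C)(C)C(C)(C)C | intermediate
40 | C6 carboxylic acid | C1[C@@H]2CC(=O)[C@H]3[C@@]4(CCC[C@@](C)(CO[Si](C)(C)C(C)(C)C)[C@H]4C(=O)O)COC(=O)[C@]3(C2)[C@@H]1O[Si](C)(C)C(C)(C)C | intermediate
41 | 15,19-dihydroxy C6 acid | C1[C@@H]2CC(=O)[C@H]3[C@@]4(CCC[C@@](C)(CO)[C@H]4C(=O)O)COC(=O)[C@]3(C2)[C@@H]1O | intermediate
42 | 17-nor bis-lactone, endo 15-OH, 11-oxo | C1[C@@H]2CC(=O)[C@H]3[C@@]4(CCC[C@@]5(C)COC(=O)[C@H]54)COC(=O)[C@]3(C2)[C@@H]1O | intermediate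
43 | 17-nor bis-lactone 11,15-dione | C1[C@@H]2CC(=O)[C@H]3[C@@]4(CCC[C@@]5(C)COC(=O)[C@H]54)COC(=O)[C@]3(C2)C1=O | intermediate
44 | C15=C16 lithium enolate of 43 | C=1[C@@H]2CC(=O)[C@H]3[C@@]4(CCC[C@@]5(C)COC(=O)[C@H]54)COC(=O)[C@]3(C2)C=1O[Li] | intermediate
45 | exo C16 (dimethylamino)methyl ketone | CN(C)C[C@H]1[C@@H]2CC(=O)[C@H]3[C@@]4(CCC[C@@]5(C)COC(=O)[C@H]54)COC(=O)[C@]3(C2)C1=O | intermediate
46 | methiodide of 45 | C[N+](C)(C)C[C@H]1[C@@H]2CC(=O)[C@H]3[C@@]4(CCC[C@@]5(C)COC(=O)[C@H]54)COC(=O)[C@]3(C2)C1=O.[I-] | intermediate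
47 | 16-methylene-11,15-dione | C=C1[C@@H]2CC(=O)[C@H]3[C@@]4(CCC[C@@]5(C)COC(=O)[C@H]54)COC(=O)[C@]3(C2)C1=O | intermediate
48 | 11-oxo allylic alcohol (endo 15-OH) | C=C1[C@@H]2CC(=O)[C@H]3[C@@]4(CCC[C@@]5(C)COC(=O)[C@H]54)COC(=O)[C@]3(C2)[C@@H]1O | intermediate
49 | guidongnin | C=C1[C@@H]2C[C@@H](O)[C@H]3[C@@]4(CCC[C@@]5(C)COC(=O)[C@H]54)COC(=O)[C@]3(C2)[C@@H]1O | target

## Step count

- Total step count: 29.
- Longest linear sequence: 21 steps (steps 1–9 and 18–29).

## Steps most likely to fail

**1. Step 20.**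
The C5=C10 alkene is deactivated by two allylic oxygens and may open the epoxide too slowly, so a hydride shift to the 3-ketone could take over. The C10 cation may also be intercepted by the ester carbonyl oxygen or lose a proton before the ester has turned into its s-cis form.

Fallback, setting out from 32 and coming back at 35, makes the two bonds one after the other by known reactions.
- MeAlCl2 acting on 32 without an enol silane should stop, as with epoxygeranyl esters, at the monocyclic 3-hydroxy-1(10)-ene keto ester F1.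
- Markovnikov addition of HCl gives the tertiary C10 chloride F2.
- Deprotonation with the chiral lithium amide of step 19 in the presence of Me3SiCl gives the trimethylsilyl enol ether 3-O-trimethylsilyl ether F3.
- TiCl4 at −78 °C ionises the tertiary chloride for the Lewis acid tert-alkylation of the silyl enol ether. The same facial arguments apply at C9 and C10, and acidic work-up frees O3 to give 35.

**2. Step 19.**
Regiocontrol of the deprotonation may be poor, because the large ester next to C9 favours loss of the C12 proton against the preference of the base.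

Fallback, setting out from 32 and coming back at 35.
- Claisen condensation with ethyl formate (NaH, THF) runs under equilibrium control to C12, because a hydroxymethylene group at C9 would eclipse the C8–C7 bond. This gives the 12-hydroxymethylene ketone F4.
- Double deprotonation with KN(SiMe3)2 and silylation with TBSOTf give the 1,3-bis(silyloxy)diene F5. Here C9 is the only nucleophilic terminus and is more nucleophilic than in 34.
- Cyclisation with MeAlCl2 as in step 20 gives the 12-hydroxymethylene spirolactone F6.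
- Retro-Claisen deformylation (K2CO3, aqueous MeOH) leads to 35.

**3. Step 27.**
The C11 ketone may be enolised toward C12 in competition, leading to Mannich reaction at the wrong carbon. The same lack of discrimination between the two ketones would also trouble step 28.

Fallback, setting out from 42 and coming back at 49, removes the second ketone first.
- The endo 15-OH already present in 42 directs Me4NBH(OAc)3 to the endo face of C11, giving the 11,15-diol F7.
- The more open equatorial 11-OH is silylated (Et3SiCl, imidazole) to the 11-O-triethylsilyl ether F8.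
- Dess–Martin oxidation gives the 15-ketone F9.
- Direct Mannich-type methylenation (paraformaldehyde, diisopropylammonium trifluoroacetate, THF, reflux) at the only enolisable position gives the enone F10.
- Luche reduction gives the endo allylic alcohol F11.
- HF·pyridine frees O11 to give 49.

## Further compounds

F1 | step 20 | monocyclic 3-hydroxy-1(10)-ene keto ester | C1[C@@H]2CC(=O)C[C@](C2)(C(=O)OCC3=CC[C@@H](O)[C@@](C)(CO[Si](C)(C)C(C)(C)C)[C@H]3COCc4ccccc4)[C@@H]1O[Si](C)(C)C(C)(C)C
F2 | step 20 | tertiary C10 chloride (C10 epimers) | C1[C@@H]2CC(=O)C[C@](C2)(C(=O)OCC3(Cl)CC[C@@H](O)[C@@](C)(CO[Si](C)(C)C(C)(C)C)[C@H]3COCc4ccccc4)[C@@H]1O[Si](C)(C)C(C)(C)C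
F3 | step 20 | trimethylsilyl enol ether 3-O-trimethylsilyl ether of F2 | C1[C@@H]2CC(O[Si](C)(C)C)=C[C@](C2)(C(=O)OCC3(Cl)CC[C@@H](O[Si](C)(C)C)[C@@](C)(CO[Si](C)(C)C(C)(C)C)[C@H]3COCc4ccccc4)[C@@H]1O[Si](C)(C)C(C)(C)C
F4 | step 19 | 12-hydroxymethylene ketone of 32 | C1[C@@H]2/C(=C/O)C(=O)C[C@](C2)(C(=O)OC/C(=C\COCc3ccccc3)CC[C@H]4O[C@@]4(C)CO[Si](C)(C)C(C)(C)C)[C@@H]1O[Si](C)(C)C(C)(C)C
F5 | step 19 | 1,3-bis(silyloxy)diene from F4 | C1[C@@H]2/C(=C/O[Si](C)(C)C(C)(C)C)C(O[Si](C)(C)C(C)(C)C)=C[C@](C2)(C(=O)OC/C(=C\COCc3ccccc3)CC[C@H]4O[C@@]4(C)CO[Si](C)(C)C(C)(C)C)[C@@H]1O[Si](C)(C)C(C)(C)C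
F6 | step 19 | 12-hydroxymethylene spirolactone | C1[C@@H]2/C(=C/O)C(=O)[C@H]3[C@@]4(CC[C@@H](O)[C@@](C)(CO[Si](C)(C)C(C)(C)C)[C@H]4COCc5ccccc5)COC(=O)[C@]3(C2)[C@@H]1O[Si](C)(C)C(C)(C)C
F7 | step 27 | 17-nor 11,15-diol | C1[C@@H]2C[C@@H](O)[C@H]3[C@@]4(CCC[C@@]5(C)COC(=O)[C@H]54)COC(=O)[C@]3(C2)[C@@H]1O
F8 | step 27 | 11-O-triethylsilyl ether of F7 | C1[C@@H]2C[C@@H](O[Si](CC)(CC)CC)[C@H]3[C@@]4(CCC[C@@]5(C)COC(=O)[C@H]54)COC(=O)[C@]3(C2)[C@@H]1O
F9 | step 27 | 11-O-triethylsilyl 15-ketone | C1[C@@H]2C[C@@H](O[Si](CC)(CC)CC)[C@H]3[C@@]4(CCC[C@@]5(C)COC(=O)[C@H]54)COC(=O)[C@]3(C2)C1=O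
F10 | step 27 | 11-O-triethylsilyl 16-methylene 15-ketone | C=C1[C@@H]2C[C@@H](O[Si](CC)(CC)CC)[C@H]3[C@@]4(CCC[C@@]5(C)COC(=O)[C@H]54)COC(=O)[C@]3(C2)C1=O
F11 | step 27 | 11-O-triethylsilyl guidongnin | C=C1[C@@H]2C[C@@H](O[Si](CC)(CC)CC)[C@H]3[C@@]4(CCC[C@@]5(C)COC(=O)[C@H]54)COC(=O)[C@]3(C2)[C@@H]1O
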